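**Retrosynthetic overview**

1. Lespeflorin B1 (16) comes from global desilylation of 15, and 15 from twofold allyl-to-prenyl cross-metathesis of the bis-allyl, bis-TIPS (2R,3R)-dihydroflavonol 14.
2. Key disconnection: the bond from B-ring C1' to pyranone C2. 14 is made from the achiral chromone 9 and the B-ring arylzinc (from bromide 4) by Rh/(S)-BINAP-catalysed asymmetric 1,4-arylation with in situ O-silylation, telescoped with anti-selective Rubottom hydroxylation at C3.
3. Enabling feature: in the pyranone ring C2 carries the ring oxygen O1 and is β to the C4 ketone through C3. At the chromone oxidation level (C2=C3) it is therefore the electrophilic terminus of a vinylogous ester, and C3 emerges as the enol-silane carbon that takes the hydroxyl anti to the new aryl group.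
4. Ring order: A ring and B ring are bought as arenes (5 and 1). The pyranone ring is closed before the key step (7 to 9); the key step closes no ring. The side chains are carried as allyl groups (Claisen rearrangement on the B ring, Stille coupling on the A ring).

Key step: step 7

Assumption: the sense of induction of Rh/(S)-BINAP on the chromone is taken from its behaviour with cyclic enones (aryl delivery giving the 2S enol silane, which is 2R once C3 carries oxygen); should the sense prove opposite, (R)-BINAP is used.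

**Route**

Step 1
Reactants: 1 4-bromophenol
Product: 2 1-bromo-4-(prop-2-en-1-yloxy)benzene
Conditions: allyl bromide, K2CO3, acetone, reflux
Reagents that add atoms: allyl bromide, C=CCBr
Why: Williamson ether synthesis of a phenoxide with a reactive allylic bromide should give clean O-allylation.

Step 2
Reactants: 2 1-bromo-4-(prop-2-en-1-yloxy)benzene
Product: 3 2-allyl-4-bromophenol
Conditions: N,N-diethylaniline, 200 °C
Reagents that add atoms: none
Why: Aromatic Claisen rearrangement ([3,3]-shift, then tautomerisation) should place the allyl group ortho to oxygen, the para position being blocked by bromine and the two ortho positions being equivalent.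

Step 3
Reactants: 3 2-allyl-4-bromophenol
Product: 4 (2-allyl-4-bromophenoxy)triisopropylsilane
Conditions: TIPSCl, imidazole, DMF, rt
Reagents that add atoms: chlorotriisopropylsilane, CC(C)[Si](Cl)(C(C)C)C(C)C
Why: Standard silylation of a phenol should give a TIPS ether that withstands the later bromine–lithium exchange and the oxidation.

Step 4
Reactants: 5 1-(5-bromo-2,4-dihydroxyphenyl)ethan-1-one
Product: 6 1-[5-bromo-2-hydroxy-4-(triisopropylsilyloxy)phenyl]ethan-1-one
Conditions: TIPSCl (1.05 equiv), imidazole, DMF, 0 °C to rt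
Reagents that add atoms: chlorotriisopropylsilane, CC(C)[Si](Cl)(C(C)C)C(C)C
Why: Regioselective silylation should occur at the more acidic, non-chelated 4-OH, because the 2-OH is held in a hydrogen bond to the acetyl group.

Step 5
Reactants: 6 1-[5-bromo-2-hydroxy-4-(triisopropylsilyloxy)phenyl]ethan-1-one
Product: 7 1-[5-allyl-2-hydroxy-4-(triisopropylsilyloxy)phenyl]ethan-1-one
Conditions: allylSnBu3, Pd(PPh3)4 (5 mol%), toluene, 100 °C
Reagents that add atoms: allyltributylstannane, C=CC[Sn](CCCC)(CCCC)CCCC
Why: Stille coupling of the aryl bromide with an allylstannane runs without base, so the aryl silyl ether and the free ortho-hydroxy ketone should persist.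

Step 6
Reactants: 7 1-[5-allyl-2-hydroxy-4-(triisopropylsilyloxy)phenyl]ethan-1-one
Product: 9 6-allyl-7-(triisopropylsilyloxy)-4H-chromen-4-one, via enaminone 8 (not isolated)
Conditions: DMF-DMA, toluene, 90 °C; then p-TsOH·H2O (1.1 equiv), CH2Cl2, rt
Reagents that add atoms: N,N-dimethylformamide dimethyl acetal, COC(OC)N(C)C
Why: Condensation of the methyl ketone with the amide acetal should give the enaminone, and acid-promoted intramolecular oxa-Michael addition of the phenol with loss of dimethylamine closes the pyranone ring (enaminone route to chromones).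

Step 7
Reactants: 4 (2-allyl-4-bromophenoxy)triisopropylsilane; 9 6-allyl-7-(triisopropylsilyloxy)-4H-chromen-4-one
Product: 14 (2R,3R)-6-allyl-2-[3-allyl-4-(triisopropylsilyloxy)phenyl]-3-hydroxy-7-(triisopropylsilyloxy)chroman-4-one, via aryllithium 10 (not isolated), via arylzinc chloride 11 (not isolated), via trimethylsilyl enol ether 12 (not isolated), via silyloxy epoxide 13 (not isolated)
Conditions: 4, n-BuLi, THF, −78 °C; ZnCl2, −78 to 0 °C; then 9, [RhCl((S)-binap)]2 (5 mol% Rh), TMSCl (1.5 equiv), THF, 20 °C; pentane, filter under Ar, concentrate; DMDO (1.1 equiv), acetone/CH2Cl2, −78 °C; 10% aq. citric acid, THF, 0 °C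
Reagents that add atoms: dimethyldioxirane, CC1(C)OO1
Why: Proposed new method: transmetalation of arylzinc 11 to the (S)-BINAP–Rh(I) centre, enantioface-selective insertion of the chromone C2=C3 bond into the aryl–Rh bond and O-silylation of the resulting oxa-π-allyl rhodium by TMSCl should give enol silane 12 without a free enolate, after which DMDO epoxidises C3=C4 and mild acid opens silyloxy epoxide 13 to the α-hydroxy ketone (Rubottom oxidation). The closest known reaction types are the Rh/BINAP-catalysed asymmetric 1,4-addition of arylzinc chlorides with TMSCl to N-acyl-4-quinolones and 2,3-dihydro-4-pyridones, the Rh-catalysed asymmetric 1,4-addition of arylboronic acids to chromones, and the DMDO oxidation of flavanone silyl enol ethers to trans-3-hydroxyflavanones; new here is the arylzinc/silyl-trapping variant on a chromone and its telescoping with the oxidation. No ring is closed: the pyranone ring comes intact from 9 and only the C1'–C2 and C3–O bonds are formed. C2 is set by the catalyst, whose chiral ligand selects the enantioface of the planar chromone, and C3 is set by the substrate, because the new 2-aryl group shields one face of the enol silane so that oxygen is delivered anti to it (2,3-trans). The step needs 1,4- over 1,2-addition and catalysed over background addition (expected from the Rh cycle and the low electrophilicity of the vinylogous ester toward the arylzinc alone), configurational stability at C2 (silyl trapping avoids the enolate that would open by retro-oxa-Michael reaction) and oxidation of the enol silane before the alkenes (the side chains are carried as monosubstituted allyl groups, which react with DMDO far more slowly than an electron-rich enol ether at −78 °C).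

Step 8
Reactants: 14 (2R,3R)-6-allyl-2-[3-allyl-4-(triisopropylsilyloxy)phenyl]-3-hydroxy-7-(triisopropylsilyloxy)chroman-4-one
Product: 15 (2R,3R)-3-hydroxy-6-(3-methylbut-2-en-1-yl)-2-[3-(3-methylbut-2-en-1-yl)-4-(triisopropylsilyloxy)phenyl]-7-(triisopropylsilyloxy)chroman-4-one
Conditions: 2-methyl-2-butene (large excess), Grubbs II catalyst (5 mol%), CH2Cl2, 40 °C
Reagents that add atoms: 2-methylbut-2-ene, CC=C(C)C
Why: Olefin cross-metathesis of terminal allylarenes with excess 2-methyl-2-butene is a well-precedented allyl-to-prenyl exchange under neutral conditions that should leave the α-hydroxy ketone and both stereocentres untouched.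

Step 9
Reactants: 15 (2R,3R)-3-hydroxy-6-(3-methylbut-2-en-1-yl)-2-[3-(3-methylbut-2-en-1-yl)-4-(triisopropylsilyloxy)phenyl]-7-(triisopropylsilyloxy)chroman-4-one
Product: 16 lespeflorin B1
Conditions: TBAF, AcOH (1:1), THF, 0 °C
Reagents that add atoms: none
Why: Fluoride-mediated cleavage of both aryl silyl ethers, buffered with acetic acid, should free the phenols without base-induced retro-oxa-Michael opening or C2/C3 epimerisation and without the acid that would cyclise the ortho-prenylphenols to chromans.

**Compound list**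

1 | 4-bromophenol | Oc1ccc(Br)cc1 | starting material
2 | 1-bromo-4-(prop-2-en-1-yloxy)benzene | C=CCOc1ccc(Br)cc1 | intermediate
3 | 2-allyl-4-bromophenol | C=CCc1cc(Br)ccc1O | intermediate
4 | (2-allyl-4-bromophenoxy)triisopropylsilane | C=CCc1cc(Br)ccc1O[Si](C(C)C)(C(C)C)C(C)C | intermediate
5 | 1-(5-bromo-2,4-dihydroxyphenyl)ethan-1-one | CC(=O)c1cc(Br)c(O)cc1O | starting material
6 | 1-[5-bromo-2-hydroxy-4-(triisopropylsilyloxy)phenyl]ethan-1-one | CC(=O)c1cc(Br)c(O[Si](C(C)C)(C(C)C)C(C)C)cc1O | intermediate
7 | 1-[5-allyl-2-hydroxy-4-(triisopropylsilyloxy)phenyl]ethan-1-one | CC(=O)c1cc(CC=C)c(O[Si](C(C)C)(C(C)C)C(C)C)cc1O | intermediate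
8 | (E)-1-[5-allyl-2-hydroxy-4-(triisopropylsilyloxy)phenyl]-3-(dimethylamino)prop-2-en-1-one | CN(C)/C=C/C(=O)c1cc(CC=C)c(O[Si](C(C)C)(C(C)C)C(C)C)cc1O | intermediate
9 | 6-allyl-7-(triisopropylsilyloxy)-4H-chromen-4-one | O=c1ccoc2cc(O[Si](C(C)C)(C(C)C)C(C)C)c(CC=C)cc12 | intermediate
10 | [3-allyl-4-(triisopropylsilyloxy)phenyl]lithium | C=CCc1cc([Li])ccc1O[Si](C(C)C)(C(C)C)C(C)C | intermediate
11 | [3-allyl-4-(triisopropylsilyloxy)phenyl]zinc chloride | C=CCc1cc([Zn]Cl)ccc1O[Si](C(C)C)(C(C)C)C(C)C | intermediate
12 | (2S)-6-allyl-2-[3-allyl-4-(triisopropylsilyloxy)phenyl]-7-(triisopropylsilyloxy)-4-(trimethylsilyloxy)-2H-chromene | C=CCc1cc([C@H]2Oc3cc(O[Si](C(C)C)(C(C)C)C(C)C)c(CC=C)cc3C(O[Si](C)(C)C)=C2)ccc1O[Si](C(C)C)(C(C)C)C(C)C | intermediate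
13 | (2R,3R,4R)-6-allyl-2-[3-allyl-4-(triisopropylsilyloxy)phenyl]-3,4-epoxy-7-(triisopropylsilyloxy)-4-(trimethylsilyloxy)chromane (epoxide oxygen anti to the 2-aryl group) | C=CCc1cc([C@H]2Oc3cc(O[Si](C(C)C)(C(C)C)C(C)C)c(CC=C)cc3[C@]4(O[Si](C)(C)C)O[C@H]24)ccc1O[Si](C(C)C)(C(C)C)C(C)C | intermediate
14 | (2R,3R)-6-allyl-2-[3-allyl-4-(triisopropylsilyloxy)phenyl]-3-hydroxy-7-(triisopropylsilyloxy)chroman-4-one (2,3-trans) | C=CCc1cc([C@H]2Oc3cc(O[Si](C(C)C)(C(C)C)C(C)C)c(CC=C)cc3C(=O)[C@@H]2O)ccc1O[Si](C(C)C)(C(C)C)C(C)C | intermediate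
15 | (2R,3R)-3-hydroxy-6-(3-methylbut-2-en-1-yl)-2-[3-(3-methylbut-2-en-1-yl)-4-(triisopropylsilyloxy)phenyl]-7-(triisopropylsilyloxy)chroman-4-one | CC(C)=CCc1cc([C@H]2Oc3cc(O[Si](C(C)C)(C(C)C)C(C)C)c(CC=C(C)C)cc3C(=O)[C@@H]2O)ccc1O[Si](C(C)C)(C(C)C)C(C)C | intermediate
16 | lespeflorin B1, (2R,3R)-3,7-dihydroxy-2-[4-hydroxy-3-(3-methylbut-2-en-1-yl)phenyl]-6-(3-methylbut-2-en-1-yl)chroman-4-one | CC(C)=CCc1cc([C@H]2Oc3cc(O)c(CC=C(C)C)cc3C(=O)[C@@H]2O)ccc1O | target

**Step count and risks**

Total step count: 9. Longest linear sequence: 6 steps (1, 2, 3, 7, 8, 9 from 4-bromophenol; equally 4, 5, 6, 7, 8, 9 from the bromoacetophenone).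

Steps most likely to fail:

Step 7 (proposed new method). Catalyst turnover may be slow on the electron-rich 7-silyloxychromone. An uncatalysed, silyl-activated aryl transfer may erode the enantioselectivity. The trimethylsilyl enol ether may hydrolyse before it is oxidised, returning unoxidised flavanone. The fallback uses known chemistry, sets out from 4 and 9 and rejoins the route at 12. Bromide 4 is converted (n-BuLi, B(OiPr)3, THF, −78 °C; aqueous NH4Cl) into [3-allyl-4-(triisopropylsilyloxy)phenyl]boronic acid F1. F1 is added to chromone 9 by the established Rh-catalysed asymmetric 1,4-addition of arylboronic acids to chromones (Rh(I) with a chiral bis-sulfoxide or diene ligand, aqueous toluene, base-lean) to give (2S)-6-allyl-2-[3-allyl-4-(triisopropylsilyloxy)phenyl]-7-(triisopropylsilyloxy)chroman-4-one F2. Soft enolisation of F2 (TMSOTf, Et3N, CH2Cl2, 0 °C) then gives enol silane 12, which is oxidised and hydrolysed as in step 7 to 14.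

Step 8. Exchange may stop after one of the two allyl groups, and ruthenium hydride species may move the double bonds into conjugation, giving inseparable mixtures at a late stage. The fallback sets out from 4 and 9 and rejoins the route at 15. The allyl-to-prenyl cross-metathesis is done separately on the two simple fragments: 4 gives [4-bromo-2-(3-methylbut-2-en-1-yl)phenoxy]triisopropylsilane F3 and 9 gives 6-(3-methylbut-2-en-1-yl)-7-(triisopropylsilyloxy)-4H-chromen-4-one F4. The sequence of step 7 is then run on these partners through [3-(3-methylbut-2-en-1-yl)-4-(triisopropylsilyloxy)phenyl]lithium F5, [3-(3-methylbut-2-en-1-yl)-4-(triisopropylsilyloxy)phenyl]zinc chloride F6, the bis-prenyl 4-(trimethylsilyloxy)-2H-chromene F7 and its 3,4-epoxide F8. Exactly one equivalent of DMDO is used at −78 °C so that the electron-rich enol silane is oxidised before the trisubstituted side-chain alkenes, and hydrolysis gives 15 directly.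

Step 5. Oxidative addition into the electron-rich C–Br bond next to the bulky silyl ether may be slow, with protodebromination and migration of the allyl double bond at 100 °C as competing processes. The fallback sets out from 5 and rejoins the route at 7. The coupling is moved before the silylation: Suzuki–Miyaura coupling of unprotected 5 with allylboronic acid pinacol ester (XPhos-ligated Pd precatalyst, K3PO4, THF/H2O, 60 °C) gives 1-(5-allyl-2,4-dihydroxyphenyl)ethan-1-one F9, and regioselective silylation of the 4-OH (TIPSCl, imidazole, DMF, as in step 4) gives 7.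

**Further compounds**

F1 | step 7 | [3-allyl-4-(triisopropylsilyloxy)phenyl]boronic acid | C=CCc1cc(B(O)O)ccc1O[Si](C(C)C)(C(C)C)C(C)C
F2 | step 7 | (2S)-6-allyl-2-[3-allyl-4-(triisopropylsilyloxy)phenyl]-7-(triisopropylsilyloxy)chroman-4-one | C=CCc1cc([C@H]2Oc3cc(O[Si](C(C)C)(C(C)C)C(C)C)c(CC=C)cc3C(=O)C2)ccc1O[Si](C(C)C)(C(C)C)C(C)C
F3 | step 8 | [4-bromo-2-(3-methylbut-2-en-1-yl)phenoxy]triisopropylsilane | CC(C)=CCc1cc(Br)ccc1O[Si](C(C)C)(C(C)C)C(C)C
F4 | step 8 | 6-(3-methylbut-2-en-1-yl)-7-(triisopropylsilyloxy)-4H-chromen-4-one | O=c1ccoc2cc(O[Si](C(C)C)(C(C)C)C(C)C)c(CC=C(C)C)cc12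
F5 | step 8 | [3-(3-methylbut-2-en-1-yl)-4-(triisopropylsilyloxy)phenyl]lithium | CC(C)=CCc1cc([Li])ccc1O[Si](C(C)C)(C(C)C)C(C)C
F6 | step 8 | [3-(3-methylbut-2-en-1-yl)-4-(triisopropylsilyloxy)phenyl]zinc chloride | CC(C)=CCc1cc([Zn]Cl)ccc1O[Si](C(C)C)(C(C)C)C(C)C
F7 | step 8 | (2S)-6-(3-methylbut-2-en-1-yl)-2-[3-(3-methylbut-2-en-1-yl)-4-(triisopropylsilyloxy)phenyl]-7-(triisopropylsilyloxy)-4-(trimethylsilyloxy)-2H-chromene | CC(C)=CCc1cc([C@H]2Oc3cc(O[Si](C(C)C)(C(C)C)C(C)C)c(CC=C(C)C)cc3C(O[Si](C)(C)C)=C2)ccc1O[Si](C(C)C)(C(C)C)C(C)C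
F8 | step 8 | (2R,3R,4R)-3,4-epoxy-6-(3-methylbut-2-en-1-yl)-2-[3-(3-methylbut-2-en-1-yl)-4-(triisopropylsilyloxy)phenyl]-7-(triisopropylsilyloxy)-4-(trimethylsilyloxy)chromane | CC(C)=CCc1cc([C@H]2Oc3cc(O[Si](C(C)C)(C(C)C)C(C)C)c(CC=C(C)C)cc3[C@]4(O[Si](C)(C)C)O[C@H]24)ccc1O[Si](C(C)C)(C(C)C)C(C)C
F9 | step 5 | 1-(5-allyl-2,4-dihydroxyphenyl)ethan-1-one | CC(=O)c1cc(CC=C)c(O)cc1O
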